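## Structural features

The target is a biflavonoid: two C15 units joined by one bond between C3 (sp3) of a flavanone and C3' of a flavone. The flavanone half is a 5,7-dihydroxychroman-4-one (rings A and C) with a 4-hydroxyphenyl ring B on C2. The flavone half is a 5,7-dihydroxy-2-aryl-4H-chromen-4-one whose aryl ring carries a free hydroxyl ortho to the linkage. The only stereocentres are C2 (R) and C3 (S) of ring C; they are adjacent and hold the two aryl groups trans on the pyranone. Both are fragile: C3–H is benzylic and α to the C4 ketone, and the C2–O1 bond is benzylic and β to that ketone, so base opens ring C to the 2'-hydroxychalcone and erases the configuration. Six phenols and a second, Lewis-basic chromone must be carried as well. The real difficulty is to set the 2,3-diaryl pair in absolute terms next to an enolisable ketone and to close ring C without passing through the chalcone. The key step uses the fact that ring A (C4a, C5, C6, C7, C8, C8a) is a 1,3,5-trioxygenated benzene with the C4 acyl carbon on C4a: this is the pattern of a Claisen-folded 3,5,7-triketo ester, and the two oxygens ortho to the acyl group (on C5 and C8a) are equivalent, so either can become O1.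

## Logic of the disconnections

25 to 24. The four O–CH2Ph bonds are cut. One protecting group removable under neutral hydrogenolysis is used for every phenol that is present before ring A exists, because ring C tolerates neither base nor strong Lewis acid. The forward step must leave the benzylic C2–O1 bond and the chromone C2=C3 bond alone.

24 to 23. The O1–C2 bond is cut. Ring C and the C2 configuration are traced to an open-chain carbinol of opposite configuration, closed by intramolecular etherification with inversion. Because the two ortho hydroxyls of ring A are equivalent, there is no regiochemical question. The forward step needs substitution to outrun β-elimination. The syn (S,S) series is chosen so that even an ionising pathway, steered by C3, leads to the same trans product.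

23 to 22. The O–Si bond is cut. The carbinol must stay masked while the poly-β-carbonyl chain exists (a free hydroxyl would add to the 1,3-diketone), and it must be unmasked without base, since a β-hydroxy ketone with an α-aryl group undergoes retro-aldol cleavage. A tert-butyldimethylsilyl ether removed by acidic fluoride meets both demands.

22 to 20 (through 21). The C4a–C8a bond is cut and ring A becomes a linear chain masked as a dioxinone. The regiochemistry of ring A (acyl group flanked by two oxygens) then follows from the chain and needs no aromatic substitution. The forward step must fold in the Claisen and not the aldol sense and must not expel the β-silyloxy group. In 20 the four existing phenols are benzyl ethers and the ring-A oxygens need no protection because they are created in this step.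

20 to 16 and 18; 18 to 17. The C4–C4a bond is cut, between the acyl carbon and the terminal carbon of the masked chain. This divides 20 into the chiral acid 16 and an achiral six-carbon unit that comes from 17 by a two-carbon acylation. The forward acylation must be faster than proton transfer from the carbon α to the acyl donor.

16 to 15 and 14, then to 12 and 13. The C2–C3 bond is cut. An auxiliary-controlled syn-aldol sets both stereocentres in one step from an arylacetyl imide and an aromatic aldehyde. The forward step needs a Z-enolate, tolerance of the chromone toward the boron Lewis acid, and auxiliary removal without epimerisation of the α-aryl centre.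

12 to 9 and 10; 9 to 8; 8 to 6 and 7. The N–acyl bond and then the aryl–CH2 bond are cut. The bromine of 6 serves as a robust placeholder during flavone construction and is exchanged for the acetate unit by cross-coupling. The organozinc partner must not attack the chromone carbonyl.

6 to 5; 5 to 2 and 4; 2 to 1; 4 to 3. The chromone O1–C2 bond and the enone Cα=Cβ bond are cut, which leads to an acetophenone and an aldehyde. The phenol ortho to the acetyl group must stay free through the benzylation of 1.

## Other disconnections considered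

Alternative 1: The cut is C2–C3 of ring C. The α-diazo ketone A1, whose aroyl ring carries three identical 4-(benzyloxy)benzyl ethers, would lose N2 on Rh2(S-PTTL)4. The carbene at C3 would insert into a benzylic C–H bond of one ortho ether to give the protected flavanone A2, which needs only hydrogenolysis.
- In favour: one catalytic step makes the C2–C3 bond, ring C and both stereocentres without an auxiliary. Either ortho ether will do, and the C–H bond is activated by the ether oxygen and the 4-(benzyloxy)phenyl group.
- Against: the aryl group on the carbene carbon has its own ortho benzyloxy group, placed for a 1,5-insertion to a 2,3-dihydrobenzofuran. That is normally the faster mode; the wanted closure is a 1,6-insertion. An aryl acyl carbene next to a 2,6-dioxygenated ring can also undergo Wolff rearrangement or add to an arene. Insertion tends to give the cis product under kinetic control, so C3 would need epimerisation next to a base-labile ring. Enantiocontrol for so hindered a carbene cannot be predicted with confidence.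
- Comparison: on structure both plans use the same symmetry of ring A, and the alternative is better in that ring A is bought and not built. On mechanism the chosen plan sets the pair of stereocentres through a closed aldol transition state of predictable outcome, whereas here site, diastereo- and enantioselectivity all rest on one catalyst. On step economy the alternative is clearly better (several steps shorter, one step after the key step against three) if the insertion can be made selective.

Alternative 2: The cut is C3–C4 (made by migration) together with O1–C2. The racemic trans-chalcone epoxide A3 would be opened by BF3·OEt2 at the carbon bearing the flavone-carrying aryl ring, and the aroyl group would shift to that carbon. HCl in methanol would then free the phenol from its methoxymethyl ether so that it condenses with the new aldehyde carbon to give the bis-chromone A4.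
- In favour: this is the classical chalcone-to-isoflavone route. It is convergent, carries no stereocentre and no enolisable ketone through the assembly, and the ortho benzyloxy group supports the benzylic cation that the shift requires.
- Against: A4 is flat. It lacks the 4-hydroxyphenyl group on C2 and both stereocentres. The real difficulty is postponed to an enantioselective conjugate arylation at C2 of a 3-aryl chromone (a hindered, α-arylated enone) in the presence of a second chromone, followed by face-selective protonation at C3. Precedent for conjugate arylation of chromones concerns the 3-unsubstituted ring. The Lewis acid may also strip the benzyl ether peri to a carbonyl.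
- Comparison: on structure the alternative is better in forming the C3–aryl linkage and ring C together, and equal in its use of the phloroglucinol pattern of ring A. On mechanism its key step is at least as reliable as the Claisen folding. On step economy it reaches A4 in fewer steps than the chosen plan reaches 22, but the gain is offset by the unsolved asymmetric arylation, whereas the chosen plan has both stereocentres in place before ring A is made.

Alternative 3: The cuts are O1–C2 and C4–C4a. The cis-β-lactone A5 would come from lactonisation of a syn-aldol acid of the same (S,S) series as 16, with a pivalate on ring B. The caesium phenoxide of A6 (Cs2CO3) would open it at the benzylic carbon with inversion to give the β-aryloxy acid A7. (CF3CO)2O would then form a mixed anhydride that acylates the electron-rich ring ortho to the new ether and closes ring C as A8.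
- In favour: the absolute configuration comes from the same auxiliary aldol, and the inversion that turns syn into trans is built into the lactone opening. Ring A is a commercial symmetric phenol with two equivalent ortho positions. One flask forms both bonds of the annulation, and no triphenol goes through a Mitsunobu reaction.
- Against: a 4-aryl β-lactone ionises or loses CO2 easily, hence the electron-poor pivalate in place of a benzyl ether. The phenoxide can attack the acyl carbon or remove the acidic C3–H, which opens the lactone to a 2,3-diarylacrylate. Substitution at a secondary benzylic carbon next to an aryl-bearing carbon is slow. The anhydride of an α-aryl acid can epimerise through a ketene, and A7 can lose the phenol by elimination. The pivalate needs its own removal under conditions the flavanone tolerates poorly.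
- Comparison: on structure the two plans are equal in their use of the ring-A symmetry and in their source of chirality. On mechanism both make O1–C2 by substitution with inversion at the same benzylic carbon and share the danger of β-elimination, so neither is clearly safer there; the Friedel–Crafts closure is better precedented for electron-rich rings than the Claisen folding is for so hindered a chain. On step economy the alternative is better by about three steps. The chosen plan is preferred only because it avoids the labile 4-aryl β-lactone and keeps every early phenol as a benzyl ether to the last step.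

Key step: step 13

Remark on the chemistry: 7 is taken as the commercial ether solution of the Reformatsky reagent; in names, ArF stands for 2-(benzyloxy)-5-[5,7-bis(benzyloxy)-4-oxo-4H-chromen-2-yl]phenyl.

## Route

Step 1
Reactants: 1 2',4',6'-trihydroxyacetophenone
Product: 2 1-[2,4-bis(benzyloxy)-6-hydroxyphenyl]ethan-1-one
Conditions: BnBr (2.05 equiv), K2CO3, acetone, reflux
Reagents that add atoms: benzyl bromide, BrCc1ccccc1
Why: Williamson etherification; the hydroxyl hydrogen-bonded to the acetyl carbonyl is the least nucleophilic, so two equivalents of BnBr should stop at the 4,6-dibenzyl ether and leave the phenol needed for the chromone closure.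

Step 2
Reactants: 3 3-bromo-4-hydroxybenzaldehyde
Product: 4 4-(benzyloxy)-3-bromobenzaldehyde
Conditions: BnBr, K2CO3, DMF, rt
Reagents that add atoms: benzyl bromide, BrCc1ccccc1
Why: Williamson etherification of an acidic phenol; the aldehyde and the aryl bromide are inert to carbonate.

Step 3
Reactants: 2 1-[2,4-bis(benzyloxy)-6-hydroxyphenyl]ethan-1-one; 4 4-(benzyloxy)-3-bromobenzaldehyde
Product: 5 (E)-1-[2,4-bis(benzyloxy)-6-hydroxyphenyl]-3-[4-(benzyloxy)-3-bromophenyl]prop-2-en-1-one
Conditions: KOH (50% aq.), EtOH/THF, rt
Reagents that add atoms: none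
Why: Claisen–Schmidt condensation of a methyl ketone with a non-enolisable aldehyde; E1cB dehydration of the aldol gives the E-enone, and any flavanone formed by oxa-Michael closure converges with 5 in step 4.

Step 4
Reactants: 5 (E)-1-[2,4-bis(benzyloxy)-6-hydroxyphenyl]-3-[4-(benzyloxy)-3-bromophenyl]prop-2-en-1-one
Product: 6 5,7-bis(benzyloxy)-2-[4-(benzyloxy)-3-bromophenyl]-4H-chromen-4-one
Conditions: I2 (10 mol%), DMSO, 120 °C
Reagents that add atoms: none
Why: Iodine-catalysed oxidative cyclisation of a 2'-hydroxychalcone (oxa-Michael closure, α-iodination, loss of HI), with DMSO as terminal oxidant; benzyl ethers and the aryl bromide are spectators.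

Step 5
Reactants: 6 5,7-bis(benzyloxy)-2-[4-(benzyloxy)-3-bromophenyl]-4H-chromen-4-one; 7 (2-tert-butoxy-2-oxoethyl)zinc chloride
Product: 8 tert-butyl 2-ArF-acetate
Conditions: 7 (1.5 equiv), Pd2(dba)3 (2 mol%), XPhos (8 mol%), THF, 60 °C
Reagents that add atoms: none
Why: Negishi-type α-arylation of a zinc ester enolate: oxidative addition of the aryl bromide to zerovalent palladium, transmetalation and reductive elimination; the Reformatsky reagent is too weak a base and nucleophile to attack the chromone carbonyl, and the tert-butyl ester prevents self-condensation.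

Step 6
Reactants: 8 tert-butyl 2-ArF-acetate
Product: 9 2-ArF-acetic acid
Conditions: CF3CO2H/CH2Cl2 (1:4), 0 °C to rt
Reagents that add atoms: none
Why: Acidolysis of the tert-butyl ester through the tert-butyl cation; aryl benzyl ethers and the chromone should survive brief exposure to CF3CO2H at room temperature, and no base touches the flavone.

Step 7
Reactants: 9 2-ArF-acetic acid; 10 (S)-4-benzyloxazolidin-2-one
Product: 12 (S)-4-benzyl-3-(2-ArF-acetyl)oxazolidin-2-one, via mixed pivalic anhydride 11 (not isolated)
Conditions: t-BuCOCl, Et3N, THF, −20 °C; then LiCl, 10, −20 °C to rt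
Reagents that add atoms: none
Why: Mixed-anhydride N-acylation of the oxazolidinone under LiCl/Et3N activation; the pivaloyl carbonyl is shielded, so the auxiliary attacks the arylacetyl carbonyl, and no strong base is needed.

Step 8
Reactants: 12 (S)-4-benzyl-3-(2-ArF-acetyl)oxazolidin-2-one; 13 4-(benzyloxy)benzaldehyde
Product: 14 (S)-4-benzyl-3-{(2S,3S)-2-ArF-3-[4-(benzyloxy)phenyl]-3-hydroxypropanoyl}oxazolidin-2-one
Conditions: n-Bu2BOTf (2.2 equiv), i-Pr2NEt (2.6 equiv), CH2Cl2, −78 to 0 °C; then 13, −78 to 0 °C; pH 7 buffer, MeOH
Reagents that add atoms: none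
Why: Evans syn-aldol: the Z-boron enolate reacts through a closed chair transition state with the aldehyde on the enolate face away from the auxiliary benzyl group, which sets (S) at the aryl-bearing carbon and (S) at the carbinol; the surplus n-Bu2BOTf allows for reversible coordination to the chromone carbonyl.

Step 9
Reactants: 14 (S)-4-benzyl-3-{(2S,3S)-2-ArF-3-[4-(benzyloxy)phenyl]-3-hydroxypropanoyl}oxazolidin-2-one
Product: 15 (S)-4-benzyl-3-{(2S,3S)-2-ArF-3-[4-(benzyloxy)phenyl]-3-[(tert-butyldimethylsilyl)oxy]propanoyl}oxazolidin-2-one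
Conditions: TBSOTf, 2,6-lutidine, CH2Cl2, −20 to 0 °C
Reagents that add atoms: tert-butyldimethylsilyl trifluoromethanesulfonate, CC(C)(C)[Si](C)(C)OS(=O)(=O)C(F)(F)F
Why: Silylation of a hindered secondary alcohol with a silyl triflate and a hindered pyridine; the non-nucleophilic, weakly basic medium avoids retro-aldol cleavage and leaves both stereocentres untouched.

Step 10
Reactants: 15 (S)-4-benzyl-3-{(2S,3S)-2-ArF-3-[4-(benzyloxy)phenyl]-3-[(tert-butyldimethylsilyl)oxy]propanoyl}oxazolidin-2-one
Product: 16 (2S,3S)-2-ArF-3-[4-(benzyloxy)phenyl]-3-[(tert-butyldimethylsilyl)oxy]propanoic acid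
Conditions: LiOH, H2O2 (30%), THF/H2O (3:1), 0 °C; then aq. Na2SO3; HCl to pH 3
Reagents that add atoms: hydrogen peroxide, OO (as LiOOH; source of the carboxyl OH oxygen)
Why: Hydroperoxide-mediated exocyclic cleavage of the imide; the weakly basic, strongly nucleophilic hydroperoxide should leave the α-aryl centre and the β-silyloxy group intact, and 10 is recovered.

Step 11
Reactants: 17 2,2,6-trimethyl-4H-1,3-dioxin-4-one
Product: 18 2,2-dimethyl-6-(2-oxopropyl)-4H-1,3-dioxin-4-one
Conditions: LiN(SiMe3)2 (2 equiv), THF, −78 °C; then AcCl, −78 °C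
Reagents that add atoms: acetyl chloride, CC(Cl)=O
Why: Claisen-type C-acylation of the vinylogous lithium enolate at its exocyclic carbon; the second equivalent of base is consumed by the more acidic product.

Step 12
Reactants: 16 (2S,3S)-2-ArF-3-[4-(benzyloxy)phenyl]-3-[(tert-butyldimethylsilyl)oxy]propanoic acid; 18 2,2-dimethyl-6-(2-oxopropyl)-4H-1,3-dioxin-4-one
Product: 20 6-{(5S,6S)-5-ArF-6-[4-(benzyloxy)phenyl]-6-[(tert-butyldimethylsilyl)oxy]-2,4-dioxohexyl}-2,2-dimethyl-4H-1,3-dioxin-4-one, via acyl imidazole 19 (not isolated)
Conditions: 16, CDI (1.1 equiv), THF, rt; separately 18 (3 equiv), LiN(i-Pr)2 (6 equiv), THF, −78 °C, then Et2Zn (3 equiv); add 19, −78 to −20 °C; aq. NH4Cl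
Reagents that add atoms: none
Why: Claisen-type acylation of a 1,3-dicarbonyl dianion at its terminal, most nucleophilic carbon by an acyl imidazole; Et2Zn lowers the basicity of the dianion so that acylation should outrun proton transfer from the α-aryl C–H, and the surplus dianion takes up the imidazole N–H and the acidic protons of 20.

Step 13
Reactants: 20 6-{(5S,6S)-5-ArF-6-[4-(benzyloxy)phenyl]-6-[(tert-butyldimethylsilyl)oxy]-2,4-dioxohexyl}-2,2-dimethyl-4H-1,3-dioxin-4-one
Product: 22 (2S,3S)-2-ArF-3-[4-(benzyloxy)phenyl]-3-[(tert-butyldimethylsilyl)oxy]-1-(2,4,6-trihydroxyphenyl)propan-1-one, via methyl triketo ester 21 (not isolated)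
Conditions: MeOH (30 equiv), toluene, 110 °C (sealed tube); concentrate; Mg(OMe)2 (6 equiv), MeOH, 0 °C to rt; 1 M HCl work-up, 0 °C
Reagents that add atoms: none
Why: Heating drives a retro-[4+2] loss of acetone from the dioxinone and methanol adds to the resulting acylketene, so the methyl 3,5,7-triketo ester 21 is released only at the moment of folding. Mg(OMe)2 turns 21 into a magnesium-chelated polyenolate in which the carbanion between the two ketones nearest the stereocentres (the future C4a) is held beside the ester carbonyl (the future C8a). Addition to the ester and loss of methoxide, a 6-exo-trig closure, forms the C4a–C8a bond, and enolisation of the cyclohexanetrione gives aromatic ring A. The closest known reaction type is the magnesium alkoxide Claisen cyclisation of 3,5,7-triketo esters to acylphloroglucinols, the laboratory counterpart of chalcone synthase folding. No stereocentre is formed, and the two existing ones are only carried through. The selectivity needed is Claisen over aldol folding, in which the ester α-carbon would attack the C4 ketone and give a resorcylate; the C4 ketone is flanked by a branched carbon bearing an aryl and a silyloxybenzyl group, which makes it the poorer electrophile, and the magnesium chelate activates the ester. The second requirement is that C3–H is not removed, since that would epimerise C3 or expel the silyloxy group by an E1cB path; the C4 carbonyl is already part of the delocalised polyanion, so a further deprotonation next to it should be slow at room temperature.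

Step 14
Reactants: 22 (2S,3S)-2-ArF-3-[4-(benzyloxy)phenyl]-3-[(tert-butyldimethylsilyl)oxy]-1-(2,4,6-trihydroxyphenyl)propan-1-one
Product: 23 (2S,3S)-2-ArF-3-[4-(benzyloxy)phenyl]-3-hydroxy-1-(2,4,6-trihydroxyphenyl)propan-1-one
Conditions: HF·pyridine, pyridine, THF, 0 °C to rt
Reagents that add atoms: none
Why: Fluoride-driven cleavage of the Si–O bond in a buffered, non-basic medium, which avoids the retro-aldol cleavage that basic fluoride would cause; benzyl ethers and phenols are untouched.

Step 15
Reactants: 23 (2S,3S)-2-ArF-3-[4-(benzyloxy)phenyl]-3-hydroxy-1-(2,4,6-trihydroxyphenyl)propan-1-one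
Product: 24 (2R,3S)-3-ArF-2-[4-(benzyloxy)phenyl]-5,7-dihydroxychroman-4-one
Conditions: PPh3, DIAD, THF (0.01 M), 0 °C
Reagents that add atoms: none
Why: Intramolecular Mitsunobu etherification (6-exo-tet): the acidic ring-A phenol displaces the oxyphosphonium group with inversion, (S) to (R) at C2, while C3 is not touched, so the syn diad becomes the trans-flavanone; either ortho hydroxyl gives the same product, and any ionised fraction should close anti to the C3 aryl group to the same isomer.

Step 16
Reactants: 24 (2R,3S)-3-ArF-2-[4-(benzyloxy)phenyl]-5,7-dihydroxychroman-4-one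
Product: 25 (2R,3S)-3-[5-(5,7-dihydroxy-4-oxo-4H-chromen-2-yl)-2-hydroxyphenyl]-5,7-dihydroxy-2-(4-hydroxyphenyl)chroman-4-one
Conditions: H2 (1 atm), 10% Pd/C, EtOAc/MeOH (1:1), rt
Reagents that add atoms: none
Why: Hydrogenolysis of four aryl benzyl ethers in a neutral medium, which avoids base-induced opening of ring C; the chromone double bond and the cyclic benzylic C2–O1 bond react much more slowly than O-benzyl groups.

## Compound list

1 | 2',4',6'-trihydroxyacetophenone | CC(=O)c1c(O)cc(O)cc1O | starting material
2 | 1-[2,4-bis(benzyloxy)-6-hydroxyphenyl]ethan-1-one | CC(=O)c1c(O)cc(OCc2ccccc2)cc1OCc1ccccc1 | intermediate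
3 | 3-bromo-4-hydroxybenzaldehyde | O=Cc1ccc(O)c(Br)c1 | starting material
4 | 4-(benzyloxy)-3-bromobenzaldehyde | O=Cc1ccc(OCc2ccccc2)c(Br)c1 | intermediate
5 | (E)-1-[2,4-bis(benzyloxy)-6-hydroxyphenyl]-3-[4-(benzyloxy)-3-bromophenyl]prop-2-en-1-one | O=C(/C=C/c1ccc(OCc2ccccc2)c(Br)c1)c1c(O)cc(OCc2ccccc2)cc1OCc1ccccc1 | intermediate
6 | 5,7-bis(benzyloxy)-2-[4-(benzyloxy)-3-bromophenyl]-4H-chromen-4-one | O=c1cc(-c2ccc(OCc3ccccc3)c(Br)c2)oc2cc(OCc3ccccc3)cc(OCc3ccccc3)c12 | intermediate
7 | (2-tert-butoxy-2-oxoethyl)zinc chloride | CC(C)(C)OC(=O)C[Zn]Cl | starting material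
8 | tert-butyl 2-{2-(benzyloxy)-5-[5,7-bis(benzyloxy)-4-oxo-4H-chromen-2-yl]phenyl}acetate | CC(C)(C)OC(=O)Cc1cc(-c2cc(=O)c3c(OCc4ccccc4)cc(OCc4ccccc4)cc3o2)ccc1OCc1ccccc1 | intermediate
9 | 2-{2-(benzyloxy)-5-[5,7-bis(benzyloxy)-4-oxo-4H-chromen-2-yl]phenyl}acetic acid | OC(=O)Cc1cc(-c2cc(=O)c3c(OCc4ccccc4)cc(OCc4ccccc4)cc3o2)ccc1OCc1ccccc1 | intermediate
10 | (S)-4-benzyloxazolidin-2-one | O=C1N[C@@H](Cc2ccccc2)CO1 | starting material
11 | 2-ArF-acetic pivalic anhydride | CC(C)(C)C(=O)OC(=O)Cc1cc(-c2cc(=O)c3c(OCc4ccccc4)cc(OCc4ccccc4)cc3o2)ccc1OCc1ccccc1 | intermediate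
12 | (S)-4-benzyl-3-(2-ArF-acetyl)oxazolidin-2-one | O=C(Cc1cc(-c2cc(=O)c3c(OCc4ccccc4)cc(OCc4ccccc4)cc3o2)ccc1OCc1ccccc1)N1C(=O)OC[C@@H]1Cc1ccccc1 | intermediate
13 | 4-(benzyloxy)benzaldehyde | O=Cc1ccc(OCc2ccccc2)cc1 | starting material
14 | (S)-4-benzyl-3-{(2S,3S)-2-ArF-3-[4-(benzyloxy)phenyl]-3-hydroxypropanoyl}oxazolidin-2-one | O[C@H](c1ccc(OCc2ccccc2)cc1)[C@@H](C(=O)N1C(=O)OC[C@@H]1Cc1ccccc1)c1cc(-c2cc(=O)c3c(OCc4ccccc4)cc(OCc4ccccc4)cc3o2)ccc1OCc1ccccc1 | intermediate
15 | (S)-4-benzyl-3-{(2S,3S)-2-ArF-3-[4-(benzyloxy)phenyl]-3-[(tert-butyldimethylsilyl)oxy]propanoyl}oxazolidin-2-one | CC(C)(C)[Si](C)(C)O[C@H](c1ccc(OCc2ccccc2)cc1)[C@@H](C(=O)N1C(=O)OC[C@@H]1Cc1ccccc1)c1cc(-c2cc(=O)c3c(OCc4ccccc4)cc(OCc4ccccc4)cc3o2)ccc1OCc1ccccc1 | intermediate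
16 | (2S,3S)-2-ArF-3-[4-(benzyloxy)phenyl]-3-[(tert-butyldimethylsilyl)oxy]propanoic acid | CC(C)(C)[Si](C)(C)O[C@H](c1ccc(OCc2ccccc2)cc1)[C@@H](C(=O)O)c1cc(-c2cc(=O)c3c(OCc4ccccc4)cc(OCc4ccccc4)cc3o2)ccc1OCc1ccccc1 | intermediate
17 | 2,2,6-trimethyl-4H-1,3-dioxin-4-one | CC1=CC(=O)OC(C)(C)O1 | starting material
18 | 2,2-dimethyl-6-(2-oxopropyl)-4H-1,3-dioxin-4-one | CC(=O)CC1=CC(=O)OC(C)(C)O1 | intermediate
19 | (2S,3S)-2-ArF-3-[4-(benzyloxy)phenyl]-3-[(tert-butyldimethylsilyl)oxy]-1-(1H-imidazol-1-yl)propan-1-one | CC(C)(C)[Si](C)(C)O[C@H](c1ccc(OCc2ccccc2)cc1)[C@@H](C(=O)n1ccnc1)c1cc(-c2cc(=O)c3c(OCc4ccccc4)cc(OCc4ccccc4)cc3o2)ccc1OCc1ccccc1 | intermediate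
20 | 6-{(5S,6S)-5-ArF-6-[4-(benzyloxy)phenyl]-6-[(tert-butyldimethylsilyl)oxy]-2,4-dioxohexyl}-2,2-dimethyl-4H-1,3-dioxin-4-one | CC(C)(C)[Si](C)(C)O[C@H](c1ccc(OCc2ccccc2)cc1)[C@@H](C(=O)CC(=O)CC1=CC(=O)OC(C)(C)O1)c1cc(-c2cc(=O)c3c(OCc4ccccc4)cc(OCc4ccccc4)cc3o2)ccc1OCc1ccccc1 | intermediate
21 | methyl (8S,9S)-8-ArF-9-[4-(benzyloxy)phenyl]-9-[(tert-butyldimethylsilyl)oxy]-3,5,7-trioxononanoate | CC(C)(C)[Si](C)(C)O[C@H](c1ccc(OCc2ccccc2)cc1)[C@@H](C(=O)CC(=O)CC(=O)CC(=O)OC)c1cc(-c2cc(=O)c3c(OCc4ccccc4)cc(OCc4ccccc4)cc3o2)ccc1OCc1ccccc1 | intermediate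
22 | (2S,3S)-2-ArF-3-[4-(benzyloxy)phenyl]-3-[(tert-butyldimethylsilyl)oxy]-1-(2,4,6-trihydroxyphenyl)propan-1-one | CC(C)(C)[Si](C)(C)O[C@H](c1ccc(OCc2ccccc2)cc1)[C@@H](C(=O)c1c(O)cc(O)cc1O)c1cc(-c2cc(=O)c3c(OCc4ccccc4)cc(OCc4ccccc4)cc3o2)ccc1OCc1ccccc1 | intermediate
23 | (2S,3S)-2-ArF-3-[4-(benzyloxy)phenyl]-3-hydroxy-1-(2,4,6-trihydroxyphenyl)propan-1-one | O[C@H](c1ccc(OCc2ccccc2)cc1)[C@@H](C(=O)c1c(O)cc(O)cc1O)c1cc(-c2cc(=O)c3c(OCc4ccccc4)cc(OCc4ccccc4)cc3o2)ccc1OCc1ccccc1 | intermediate
24 | (2R,3S)-3-ArF-2-[4-(benzyloxy)phenyl]-5,7-dihydroxychroman-4-one | O=C1c2c(O)cc(O)cc2O[C@@H](c2ccc(OCc3ccccc3)cc2)[C@@H]1c1cc(-c2cc(=O)c3c(OCc4ccccc4)cc(OCc4ccccc4)cc3o2)ccc1OCc1ccccc1 | intermediate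
25 | (2R,3S)-3-[5-(5,7-dihydroxy-4-oxo-4H-chromen-2-yl)-2-hydroxyphenyl]-5,7-dihydroxy-2-(4-hydroxyphenyl)chroman-4-one | O=C1c2c(O)cc(O)cc2O[C@@H](c2ccc(O)cc2)[C@@H]1c1cc(-c2cc(=O)c3c(O)cc(O)cc3o2)ccc1O | target

## Step count and least certain steps

Total step count: 16. Longest linear sequence: 14 steps (steps 1, 3 to 10 and 12 to 16, from 1 to 25).

Step 13 (key step). What may go wrong:
- aldol folding of the polyenolate toward a resorcylate;
- slow deprotonation at C3 during the exposure to methoxide, followed by loss of silanolate (E1cB) or epimerisation;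
- competing O-acylation of the acylketene to a pyranone if methanol trapping is slow (methoxide should reopen it).

The fallback builds the aryl ketone from a preformed ring A and avoids base-mediated folding. It sets out from 16 and comes back to the route at 23. 1,3,5-Tris(methoxymethoxy)benzene F1 (by exhaustive methoxymethylation of the parent triphenol) would be lithiated between two ether groups with n-BuLi and transmetalated with ZnCl2 to [2,4,6-tris(methoxymethoxy)phenyl]zinc chloride F2. Acid 16 would be converted under neutral conditions, with 1-chloro-N,N,2-trimethylprop-1-en-1-amine, into (2S,3S)-2-ArF-3-[4-(benzyloxy)phenyl]-3-[(tert-butyldimethylsilyl)oxy]propanoyl chloride F3. Pd(PPh3)4-catalysed Negishi acylation of F2 with F3 should give (2S,3S)-2-ArF-3-[4-(benzyloxy)phenyl]-3-[(tert-butyldimethylsilyl)oxy]-1-[2,4,6-tris(methoxymethoxy)phenyl]propan-1-one F4, since the arylzinc is not basic enough to enolise the acyl chloride. HCl in MeOH/THF would then remove the three acetals and the silyl group to give 23. If the benzylic carbinol ionises under the acid, capture by an ortho phenol anti to the C3 aryl group would lead on to 24.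

Step 12. What may go wrong: proton transfer from the α-aryl C–H of 19 to the dianion competing with C-acylation, which would lead to epimerisation at C3, ketene formation and β-elimination of the silyloxy group.

The fallback replaces the strongly basic dianion by soft enolisation. It sets out from 16 and 18 and comes back at 20. The dianion of 18 and allyl chloroformate would give allyl 4-(2,2-dimethyl-4-oxo-4H-1,3-dioxin-6-yl)-3-oxobutanoate F5. F5 would be C-acylated at its central methylene by the acid chloride F3 (made from 16 as described above) with MgCl2 and pyridine in CH2Cl2 at 0 °C. This would give allyl (4S,5S)-4-ArF-5-[4-(benzyloxy)phenyl]-5-[(tert-butyldimethylsilyl)oxy]-2-[2-(2,2-dimethyl-4-oxo-4H-1,3-dioxin-6-yl)acetyl]-3-oxopentanoate F6. Pd(PPh3)4 and morpholine would remove the allyl group, and decarboxylation of the β-keto acid would give 20.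

Step 15. What may go wrong: β-elimination of the activated oxyphosphonium group toward the α-aryl chalcone, followed by unselective oxa-Michael closure and loss of configuration at both centres; also intermolecular etherification through the para phenol.

The fallback changes the controlling element from inversion at C2 to substrate control by C3. It sets out from 23 and comes back at 24, with no new compound. Catalytic camphorsulfonic acid in CH2Cl2 at −20 °C would ionise the 4-(benzyloxy)benzylic carbinol, and the ortho phenol should capture the cation anti to the C3 aryl group, giving the trans isomer 24.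

Step 10. What may go wrong: attack of hydroperoxide at the ring carbonyl of the hindered imide (endocyclic cleavage) and base-mediated epimerisation of the α-aryl centre.

The fallback replaces hydrolysis by thiolysis and uses the thioester directly as acyl donor. It sets out from 15 and comes back at 20. EtSLi (from ethanethiol and n-BuLi) in THF at 0 °C would give S-ethyl (2S,3S)-2-ArF-3-[4-(benzyloxy)phenyl]-3-[(tert-butyldimethylsilyl)oxy]propanethioate F7 and release 10. F7 would then acylate the Et2Zn-modified dianion of 18 to give 20.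

Step 16. What may go wrong: over-reduction, either hydrogenolysis of the benzylic C2–O1 bond toward a dihydrochalcone or saturation of the chromone C2=C3 bond.

The fallback removes the benzyl groups without hydrogen. It sets out from 24 and comes back at 25, with no new compound: BCl3 and pentamethylbenzene in CH2Cl2 at −78 °C, where the arene traps the benzyl cations.

## Further compounds

F1 | step 13 | 1,3,5-tris(methoxymethoxy)benzene | COCOc1cc(OCOC)cc(OCOC)c1
F2 | step 13 | [2,4,6-tris(methoxymethoxy)phenyl]zinc chloride | COCOc1cc(OCOC)c([Zn]Cl)c(OCOC)c1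
F3 | step 13 | (2S,3S)-2-ArF-3-[4-(benzyloxy)phenyl]-3-[(tert-butyldimethylsilyl)oxy]propanoyl chloride | CC(C)(C)[Si](C)(C)O[C@H](c1ccc(OCc2ccccc2)cc1)[C@@H](C(=O)Cl)c1cc(-c2cc(=O)c3c(OCc4ccccc4)cc(OCc4ccccc4)cc3o2)ccc1OCc1ccccc1
F4 | step 13 | (2S,3S)-2-ArF-3-[4-(benzyloxy)phenyl]-3-[(tert-butyldimethylsilyl)oxy]-1-[2,4,6-tris(methoxymethoxy)phenyl]propan-1-one | CC(C)(C)[Si](C)(C)O[C@H](c1ccc(OCc2ccccc2)cc1)[C@@H](C(=O)c1c(OCOC)cc(OCOC)cc1OCOC)c1cc(-c2cc(=O)c3c(OCc4ccccc4)cc(OCc4ccccc4)cc3o2)ccc1OCc1ccccc1
F5 | step 12 | allyl 4-(2,2-dimethyl-4-oxo-4H-1,3-dioxin-6-yl)-3-oxobutanoate | C=CCOC(=O)CC(=O)CC1=CC(=O)OC(C)(C)O1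
F6 | step 12 | allyl (4S,5S)-4-ArF-5-[4-(benzyloxy)phenyl]-5-[(tert-butyldimethylsilyl)oxy]-2-[2-(2,2-dimethyl-4-oxo-4H-1,3-dioxin-6-yl)acetyl]-3-oxopentanoate | CC(C)(C)[Si](C)(C)O[C@H](c1ccc(OCc2ccccc2)cc1)[C@@H](C(=O)C(C(=O)OCC=C)C(=O)CC1=CC(=O)OC(C)(C)O1)c1cc(-c2cc(=O)c3c(OCc4ccccc4)cc(OCc4ccccc4)cc3o2)ccc1OCc1ccccc1
F0 | step 15 | none | none
F7 | step 10 | S-ethyl (2S,3S)-2-ArF-3-[4-(benzyloxy)phenyl]-3-[(tert-butyldimethylsilyl)oxy]propanethioate | CC(C)(C)[Si](C)(C)O[C@H](c1ccc(OCc2ccccc2)cc1)[C@@H](C(=O)SCC)c1cc(-c2cc(=O)c3c(OCc4ccccc4)cc(OCc4ccccc4)cc3o2)ccc1OCc1ccccc1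
F0 | step 16 | none | none
A1 | alternative 1 | 2-ArF-2-diazo-1-(2,4,6-tris{[4-(benzyloxy)benzyl]oxy}phenyl)ethan-1-one | [N-]=[N+]=C(C(=O)c1c(OCc2ccc(OCc3ccccc3)cc2)cc(OCc2ccc(OCc3ccccc3)cc2)cc1OCc1ccc(OCc2ccccc2)cc1)c1cc(-c2cc(=O)c3c(OCc4ccccc4)cc(OCc4ccccc4)cc3o2)ccc1OCc1ccccc1
A2 | alternative 1 | (2R,3S)-3-ArF-2-[4-(benzyloxy)phenyl]-5,7-bis{[4-(benzyloxy)benzyl]oxy}chroman-4-one | O=C1c2c(OCc3ccc(OCc4ccccc4)cc3)cc(OCc3ccc(OCc4ccccc4)cc3)cc2O[C@@H](c2ccc(OCc3ccccc3)cc2)[C@@H]1c1cc(-c2cc(=O)c3c(OCc4ccccc4)cc(OCc4ccccc4)cc3o2)ccc1OCc1ccccc1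
A3 | alternative 2 | trans-(3-ArF-oxiran-2-yl)[2,4-bis(benzyloxy)-6-(methoxymethoxy)phenyl]methanone (racemic, one enantiomer drawn) | COCOc1cc(OCc2ccccc2)cc(OCc2ccccc2)c1C(=O)[C@@H]1O[C@H]1c1cc(-c2cc(=O)c3c(OCc4ccccc4)cc(OCc4ccccc4)cc3o2)ccc1OCc1ccccc1
A4 | alternative 2 | 5,7-bis(benzyloxy)-3-ArF-4H-chromen-4-one | O=c1c(-c2cc(-c3cc(=O)c4c(OCc5ccccc5)cc(OCc5ccccc5)cc4o3)ccc2OCc2ccccc2)coc2cc(OCc3ccccc3)cc(OCc3ccccc3)c12
A5 | alternative 3 | 4-[(2S,3S)-3-ArF-4-oxooxetan-2-yl]phenyl pivalate | O=C1O[C@H](c2ccc(OC(=O)C(C)(C)C)cc2)[C@@H]1c1cc(-c2cc(=O)c3c(OCc4ccccc4)cc(OCc4ccccc4)cc3o2)ccc1OCc1ccccc1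
A6 | alternative 3 | 3,5-bis(benzyloxy)phenol | Oc1cc(OCc2ccccc2)cc(OCc2ccccc2)c1
A7 | alternative 3 | (2S,3R)-2-ArF-3-[3,5-bis(benzyloxy)phenoxy]-3-[4-(pivaloyloxy)phenyl]propanoic acid | c1c(OCc2ccccc2)cc(OCc2ccccc2)cc1O[C@@H](c1ccc(OC(=O)C(C)(C)C)cc1)[C@@H](C(=O)O)c1cc(-c2cc(=O)c3c(OCc4ccccc4)cc(OCc4ccccc4)cc3o2)ccc1OCc1ccccc1
A8 | alternative 3 | 4-[(2R,3S)-5,7-bis(benzyloxy)-3-ArF-4-oxochroman-2-yl]phenyl pivalate | O=C1c2c(OCc3ccccc3)cc(OCc3ccccc3)cc2O[C@@H](c2ccc(OC(=O)C(C)(C)C)cc2)[C@@H]1c1cc(-c2cc(=O)c3c(OCc4ccccc4)cc(OCc4ccccc4)cc3o2)ccc1OCc1ccccc1
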